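**Plan**

- Retrosynthesis: the exocyclic C3=CH2 bond is traced back to a C3–CH2OH group (mesylate elimination) and the C4 carboxyl group to a C4 vinyl group (ozonolysis, Pinnick oxidation).
- In the γ-lactone ring (O1, C2 carbonyl, C3, C4, C5) the neighbours C3 and C4 are the α and β carbons of the C2 carbonyl and each bears one exocyclic carbon. The C4–vinyl and C3–CH2OH bonds are therefore cut together, back to a C3=C4 butenolide, a vinyl cuprate and formaldehyde.
- The butenolide is cut at C3=C4 (ring-closing metathesis of an acrylate) and at the bond from C5 to the vinyl carbon (Grignard addition to 14-acetoxytetradecanal, made from the C14 diol).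
- Forward: the C14 chain is desymmetrised and extended by vinyl, the only ring is closed by metathesis, the two one-carbon branches are added in one flask, then the oxidation levels are adjusted.
- Stereochemistry: C5 (R) comes from a lipase kinetic resolution of the allylic alcohol; C4 (S) from cuprate addition anti to the C5 chain; C3 is stereogenic only transiently.

Key step: step 7

Remark: the discussion uses lactone numbering (O1, C2=O, C3, C4, C5 bearing the chain), while the systematic names use oxolane numbering; monomeric formaldehyde, cracked from commercial paraformaldehyde just before use, is counted as a commercial starting material.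

**Route**

Step 1
Reactants: 1 tetradecane-1,14-diol
Product: 2 14-hydroxytetradecyl acetate
Conditions: Ac2O (1.0 equiv), pyridine, THF, 0 °C to rt; chromatography, recovered 1 recycled
Reagents that add atoms: acetic anhydride, CC(=O)OC(C)=O
Why: Statistical mono-O-acylation of a symmetrical diol with one equivalent of anhydride should give the monoacetate, which differs enough in polarity from diol and diacetate to be separated.

Step 2
Reactants: 2 14-hydroxytetradecyl acetate
Product: 3 14-oxotetradecyl acetate (14-acetoxytetradecanal)
Conditions: TEMPO (10 mol %), PhI(OAc)2 (1.1 equiv), CH2Cl2, rt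
Reagents that add atoms: none
Why: The oxoammonium-mediated (TEMPO) oxidation of a primary alcohol should stop at the aldehyde and leave the acetate untouched.

Step 3
Reactants: 3 14-oxotetradecyl acetate; 4 vinylmagnesium bromide
Product: 5 rac-14-hydroxyhexadec-15-en-1-yl acetate
Conditions: 4 (1.05 equiv, THF solution) added slowly to 3, THF, −78 °C; aq. NH4Cl at −78 °C
Reagents that add atoms: none
Why: Grignard 1,2-addition to the aldehyde is far faster at −78 °C than attack on the remote acetate; the carbinol centre forms racemic and is resolved in step 4.

Step 4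
Reactants: 5 rac-14-hydroxyhexadec-15-en-1-yl acetate
Product: 6 (14R)-14-hydroxyhexadec-15-en-1-yl acetate
Conditions: Novozym 435 (immobilised Candida antarctica lipase B), vinyl acetate (3 equiv), hexane, 30 °C, stopped slightly beyond half conversion; chromatography
Reagents that add atoms: none
Why: In this lipase-catalysed kinetic resolution by transesterification, the empirical size rule (vinyl as the smaller, the long chain as the larger carbinol substituent) predicts faster acetylation of the (S)-alcohol, so the (R)-alcohol should be recovered enantioenriched; acetyl exchange at the terminal acetate is degenerate.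

Step 5
Reactants: 6 (14R)-14-hydroxyhexadec-15-en-1-yl acetate; 7 acryloyl chloride
Product: 8 (3R)-16-(acetyloxy)hexadec-1-en-3-yl prop-2-enoate
Conditions: 7 (1.5 equiv), Et3N (2 equiv), DMAP (cat.), CH2Cl2, 0 °C
Reagents that add atoms: none
Why: O-Acylation of the secondary alcohol with an acid chloride does not touch the C–O bond of the stereocentre, so the configuration is retained.

Step 6
Reactants: 8 (3R)-16-(acetyloxy)hexadec-1-en-3-yl prop-2-enoate
Product: 9 13-[(2R)-5-oxo-2,5-dihydrofuran-2-yl]tridecyl acetate
Conditions: second-generation Grubbs catalyst (H2IMes)(PCy3)Cl2Ru=CHPh (5 mol %), CH2Cl2 (0.005 M), 40 °C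
Reagents that add atoms: none
Why: Ring-closing metathesis between the acrylate and vinyl termini, with loss of ethylene, should close the five-membered unsaturated lactone; the electron-poor acrylate calls for the N-heterocyclic-carbene catalyst, and the stereocentre is not involved.

Step 7
Reactants: 9 13-[(2R)-5-oxo-2,5-dihydrofuran-2-yl]tridecyl acetate; 4 vinylmagnesium bromide (as its divinylcuprate); 10 formaldehyde
Product: 12 13-[(2R,3S,4R)-3-ethenyl-4-(hydroxymethyl)-5-oxooxolan-2-yl]tridecyl acetate, via bromomagnesium lactone enolate 11 (not isolated)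
Conditions: 4 (2.4 equiv), CuBr·SMe2 (1.2 equiv), THF, −78 to −40 °C; 9, −78 °C; then CH2O gas (10, from paraformaldehyde at 150 °C, Ar stream), −78 °C; aq. NH4Cl/NH3 at −78 °C
Reagents that add atoms: none
Why: The divinylcuprate made from 4 and CuBr·SMe2 should π-complex the C3=C4 bond of 9 on the face away from the C5 chain and transfer one vinyl group to C4, leaving the magnesium enolate 11 across C2–C3. Enolate 11 is then hydroxymethylated at C3 by monomeric formaldehyde 10 in an aldol addition, so the C4–vinyl and C3–CH2OH bonds form in one flask; the closest known reaction type is the tandem organocuprate conjugate addition–aldol trapping practised on cyclopentenones and 5-substituted butenolides. No ring is closed in this step. The C4 centre (S) is controlled by the C5 substituent (4,5-trans), and the C3 centre (R) by the new C4 vinyl group, which should steer formaldehyde to the opposite face (3,4-trans). The step needs facial selectivity at C4, secured by the single C5 substituent on the flat five-membered ring, and chemoselectivity for the enoate over the terminal acetate, secured by using the stoichiometric cuprate at −78 °C without free Grignard reagent. The C3 configuration carries little weight because C3 becomes trigonal in step 11, although the expected trans isomer is the one that behaves best in steps 9 to 11.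

Step 8
Reactants: 12 13-[(2R,3S,4R)-3-ethenyl-4-(hydroxymethyl)-5-oxooxolan-2-yl]tridecyl acetate
Product: 13 13-[(2R,3S,4R)-3-ethenyl-4-[(methanesulfonyloxy)methyl]-5-oxooxolan-2-yl]tridecyl acetate
Conditions: MsCl (1.2 equiv), Et3N (1.5 equiv), CH2Cl2, −30 °C, 30 min; cold aq. NH4Cl
Reagents that add atoms: methanesulfonyl chloride, CS(=O)(=O)Cl
Why: O-Sulfonylation of the primary alcohol at low temperature should give the mesylate before the amine can trigger elimination, turning the hydroxyl into an oxidation-stable leaving group; no stereocentre is touched.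

Step 9
Reactants: 13 13-[(2R,3S,4R)-3-ethenyl-4-[(methanesulfonyloxy)methyl]-5-oxooxolan-2-yl]tridecyl acetate
Product: 14 13-[(2R,3S,4R)-3-formyl-4-[(methanesulfonyloxy)methyl]-5-oxooxolan-2-yl]tridecyl acetate
Conditions: O3, CH2Cl2, −78 °C; PPh3 (1.2 equiv), −78 °C to rt; short silica pad, used at once
Reagents that add atoms: ozone, [O-][O+]=O
Why: Ozonolysis of the only C=C bond with neutral reductive work-up should give the C4 aldehyde without epimerising the centre α to the formyl group or eliminating the β-acyloxy aldehyde; mesylate, lactone and acetate are inert to ozone.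

Step 10
Reactants: 14 13-[(2R,3S,4R)-3-formyl-4-[(methanesulfonyloxy)methyl]-5-oxooxolan-2-yl]tridecyl acetate
Product: 15 (2R,3S,4R)-2-[13-(acetyloxy)tridecyl]-4-[(methanesulfonyloxy)methyl]-5-oxooxolane-3-carboxylic acid
Conditions: NaClO2 (2 equiv), NaH2PO4 (2 equiv), 2-methyl-2-butene (10 equiv), t-BuOH/H2O (4:1), 0 °C to rt
Reagents that add atoms: sodium chlorite, [Na+].[O-]Cl=O
Why: The Pinnick oxidation runs at about pH 4, where the aldehyde should go to the acid without epimerisation at C4 and without loss of the mesylate; 2-methyl-2-butene scavenges the hypochlorous acid.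

Step 11
Reactants: 15 (2R,3S,4R)-2-[13-(acetyloxy)tridecyl]-4-[(methanesulfonyloxy)methyl]-5-oxooxolane-3-carboxylic acid
Product: 16 (2R,3S)-2-[13-(acetyloxy)tridecyl]-4-methylidene-5-oxooxolane-3-carboxylic acid
Conditions: DBU (2.2 equiv), CH2Cl2, 0 °C; then cold 1 M HCl
Reagents that add atoms: none
Why: After the acid is deprotonated, the second equivalent of DBU should remove the lactone α-hydrogen at C3 and expel the mesylate (E1cB-type β-elimination) to give the exocyclic methylene; the C4 carboxylate disfavours deprotonation at C4, which guards against epimerisation and double-bond migration, and its trans relation to the CH2OMs group prevents lactonisation.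

**Compound list**

1 | tetradecane-1,14-diol | OCCCCCCCCCCCCCCO | starting material
2 | 14-hydroxytetradecyl acetate | OCCCCCCCCCCCCCCOC(C)=O | intermediate
3 | 14-oxotetradecyl acetate (14-acetoxytetradecanal) | O=CCCCCCCCCCCCCCOC(C)=O | intermediate
4 | vinylmagnesium bromide | C=C[Mg]Br | starting material
5 | rac-14-hydroxyhexadec-15-en-1-yl acetate | C=CC(O)CCCCCCCCCCCCCOC(C)=O | intermediate
6 | (14R)-14-hydroxyhexadec-15-en-1-yl acetate | C=C[C@H](O)CCCCCCCCCCCCCOC(C)=O | intermediate
7 | acryloyl chloride | C=CC(=O)Cl | starting material
8 | (3R)-16-(acetyloxy)hexadec-1-en-3-yl prop-2-enoate | C=CC(=O)O[C@H](CCCCCCCCCCCCCOC(C)=O)C=C | intermediate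
9 | 13-[(2R)-5-oxo-2,5-dihydrofuran-2-yl]tridecyl acetate | O=C1O[C@H](CCCCCCCCCCCCCOC(C)=O)C=C1 | intermediate
10 | formaldehyde (monomer, cracked from paraformaldehyde) | C=O | starting material
11 | bromomagnesium (4S,5R)-5-[13-(acetyloxy)tridecyl]-4-ethenyl-4,5-dihydrofuran-2-olate (lactone enolate, formed in the flask, not isolated) | C1=C(O[Mg]Br)O[C@H](CCCCCCCCCCCCCOC(C)=O)[C@H]1C=C | intermediate
12 | 13-[(2R,3S,4R)-3-ethenyl-4-(hydroxymethyl)-5-oxooxolan-2-yl]tridecyl acetate (2,3-trans, 3,4-trans) | OC[C@@H]1C(=O)O[C@H](CCCCCCCCCCCCCOC(C)=O)[C@H]1C=C | intermediate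
13 | 13-[(2R,3S,4R)-3-ethenyl-4-[(methanesulfonyloxy)methyl]-5-oxooxolan-2-yl]tridecyl acetate | CS(=O)(=O)OC[C@@H]1C(=O)O[C@H](CCCCCCCCCCCCCOC(C)=O)[C@H]1C=C | intermediate
14 | 13-[(2R,3S,4R)-3-formyl-4-[(methanesulfonyloxy)methyl]-5-oxooxolan-2-yl]tridecyl acetate | CS(=O)(=O)OC[C@@H]1C(=O)O[C@H](CCCCCCCCCCCCCOC(C)=O)[C@H]1C=O | intermediate
15 | (2R,3S,4R)-2-[13-(acetyloxy)tridecyl]-4-[(methanesulfonyloxy)methyl]-5-oxooxolane-3-carboxylic acid | CS(=O)(=O)OC[C@@H]1C(=O)O[C@H](CCCCCCCCCCCCCOC(C)=O)[C@H]1C(=O)O | intermediate
16 | (2R,3S)-2-[13-(acetyloxy)tridecyl]-4-methylidene-5-oxooxolane-3-carboxylic acid | C=C1C(=O)O[C@H](CCCCCCCCCCCCCOC(C)=O)[C@H]1C(=O)O | target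

**Count and risks**

Total step count: 11. Longest linear sequence: 11 steps (1 to 16).

Steps most likely to fail:

1. Step 7. The enolate may be captured incompletely or unselectively by gaseous formaldehyde (proton transfer, oligomerisation of formaldehyde, double hydroxymethylation). The fallback sets out from 9: the same cuprate is added in the presence of Me3SiCl (THF, −78 °C), which accelerates the conjugate addition and traps the enolate as the trimethylsilyl ketene acetal 13-[(2R,3S)-3-ethenyl-5-[(trimethylsilyl)oxy]-2,3-dihydrofuran-2-yl]tridecyl acetate F1. After a non-aqueous work-up, crude F1 would be hydroxymethylated in a Mukaiyama aldol reaction with formaldehyde 10 and TiCl4 in CH2Cl2 at −78 °C; aqueous work-up returns to the route at 12.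

2. Step 11. The amine base may move the exocyclic double bond into the ring or epimerise C4. The fallback sets out from 15: sodium benzeneselenolate (PhSeSePh, NaBH4, EtOH/THF, 0 °C) replaces the mesylate, by direct displacement or by addition to any methylene lactone formed, to give the selenide (2R,3S,4S)-2-[13-(acetyloxy)tridecyl]-5-oxo-4-[(phenylselanyl)methyl]oxolane-3-carboxylic acid F2. Oxidation with H2O2 in THF at 0 °C to rt gives the selenoxide, whose syn-elimination can only take the C3 hydrogen and should deliver 16 without base.

3. Step 9. The aldehyde may be lost during isolation through β-elimination of the lactone oxygen, epimerisation at C4, or intramolecular alkylation of its enol by the mesylate. The fallback sets out from 13: RuCl3 (cat.) and NaIO4 in MeCN/CCl4/H2O at rt cleave the vinyl group directly to the carboxylic acid, so that no aldehyde is handled, and the route is rejoined at 15; this fallback makes no new compound (F0).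

**Further compounds**

F1 | step 7 | 13-[(2R,3S)-3-ethenyl-5-[(trimethylsilyl)oxy]-2,3-dihydrofuran-2-yl]tridecyl acetate | C1=C(O[Si](C)(C)C)O[C@H](CCCCCCCCCCCCCOC(C)=O)[C@H]1C=C
F2 | step 11 | (2R,3S,4S)-2-[13-(acetyloxy)tridecyl]-5-oxo-4-[(phenylselanyl)methyl]oxolane-3-carboxylic acid | c1ccccc1[Se]C[C@@H]2C(=O)O[C@H](CCCCCCCCCCCCCOC(C)=O)[C@H]2C(=O)O
F0 | step 9 | none | none
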